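The readings were computed for an exercise.

You have no rate constants for this flask, so every rate here is read from the two runs, as a fraction of the charge per minute.

| flask | substrate | gas phase | remark | time |
|---|---|---|---|---|
| north | 0.080 M | 16 mM (held) | run made earlier |  |
| south | 0.32 M | 16 mM (held) | run made earlier |  |
| flask | 0.16 M | 16 mM (held) |  | 25 min |

| north: time / min | north: target / % | south: time / min | south: target / % |
|---|---|---|---|
| 1.50 | 3 | 2.00 | 1 |
| 3.00 | 8 | 5.00 | 10 |
| 6.00 | 12 | 10.0 | 8 |
| 10.0 | 19 | 15.0 | 12 |
| 20.0 | 25 | 20.0 | 15 |

(readings scatter by 1.5 percentage points)

* how much target there is at 25 min, in percent of the substrate charged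
* concentration of dissolved gas in solution at 25 min, in percent of saturation

- at the start none of the gas phase is in solution

North starts at 0.0267 min⁻¹ and south at 0.0200 min⁻¹. These are close although the south charge is 4.00 times larger, so by my reckoning the gas supply keeps up and dissolved gas stays near saturation. Making is then pseudo-first-order in substrate.

What slows it? South stands lower than north at 20.0 min, so I take target to be lost by meeting substrate, at a rate that grows with the charge. Making equals losing at the ceiling yield, the percentage of the charge at which target stops growing, and it varies inversely with [substrate]₀. South's last reading, taken as its ceiling, gives 30.0% here, 0.301 higher in log10.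

The climb takes 11.2 min. Near the ceiling, substrate goes twice over, so its factor at 25 min is 0.264, and the 25 min shrink to 13.8 min of full-speed time. The ceiling's factor is 0.293. Together they take the rate down −1.11 in log10, so I expect 21.2%.

The forecast says 25% and 32%, on “partial gas-transfer limitation”.

The flask gives 19.2% of target, and dissolved gas at 99.0%.

    substrate → side product A (k = 5.10 × 10⁻⁵ s⁻¹)
    substrate + target → side product B (k = 0.0120 M⁻¹ s⁻¹)
    gas phase ⇌ dissolved gas, rate k3*(csat - [dissolved gas]) (kL = 1.20 s⁻¹)
    substrate + dissolved gas → target (k = 0.0280 M⁻¹ s⁻¹)
    2 dissolved gas → homo dimer (k = 0.350 M⁻¹ s⁻¹)

The flask reached 0.640 of the ceiling I estimated from south's scattered reading, and 0.832 of the ceiling that the constants above give, making constant over losing constant times [dissolved gas]. The neighbouring flask is charged at 0.64 M and read at the same time. Its charge is 4.00 times larger, so my estimate of its ceiling, carried over from that same reading, is 7.50%. Its climb takes 2.81 min, which is short against the 13.8 min of full-speed time, so I expect it at its ceiling. The ceiling falls 0.602 in log10 from this flask, while the simulated yields fall 0.524. The neighbouring flask holds 5.74% of target, 0.765 of that estimate, and 0.997 of the 5.76% that the constants give as its ceiling.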